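**Retrosynthetic overview** (azulene numbering: C-3 = isopropyl carbinol, C-3a = ring-fusion CH, C-4 = acyloxy carbon, C-8a = quaternary methyl carbon)
1. Target 30 ⇒ diol 27 + O-acetylsalicyloyl chloride 28 (esterify the secondary 4-OH, then free the phenol).
2. 27 ⇒ diene diol 26 by ring-closing metathesis (seven-membered ring, formed last); 26 ⇒ β-hydroxy aldehyde 22 + methallyl metal 23 (carbonyl allylation sets C-4).
3. 22 ⇒ cyclopentanone 19 (i-Pr addition sets C-3) ⇒ cyclopentenone 18 ⇒ keto aldehyde 16 (intramolecular aldol condensation; five-membered carbocycle, formed first).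
4. 16 ⇒ lactone 10, built on chiral butenolide 4 (furfural + (+)-menthol) by the key intermolecular Michael addition of lithiated 2-methyl-1,3-dithiane 5 (C-3/C-3a bond), enolate allylation, then α-methylation (C-8a).
5. Ring order: butenolide template (later opened) → cyclopentane → cycloheptene.

Assumption: (+)-menthol, 2-methyl-1,3-dithiane, 2-methylallylmagnesium chloride solution, O-acetylsalicyloyl chloride and (−)-Ipc2BOMe are taken as commercial. The route is designed from known reaction classes and has not been run; the stereochemical outcomes of steps 3, 4, 12 and 15 are predictions.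

**Step 1**
Reactants: 1 furfural
Product: 2 5-hydroxyfuran-2(5H)-one (racemic)
Conditions: O2, hν (visible), rose bengal (cat.), MeOH, rt
Reagents that add atoms: dioxygen, O=O
Why: Singlet-oxygen [4+2] photooxygenation of the furan gives an endoperoxide that fragments in methanol (formyl carbon lost as methyl formate) to the hydroxybutenolide; its hemiacetal centre is racemic and is fixed in step 2.

**Step 2**
Reactants: 2 5-hydroxyfuran-2(5H)-one; 3 (+)-menthol
Product: 4 (5S)-5-[(1S,2R,5S)-menthyloxy]furan-2(5H)-one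
Conditions: cat. p-TsOH, toluene, reflux (Dean–Stark); crystallise (hexanes, −20 °C), mother liquor re-equilibrated with acid and recrystallised
Reagents that add atoms: none
Why: Acid-catalysed acetalisation gives two interconverting acetal epimers, and the (5S)-epimer of the (+)-menthol series crystallises out (crystallisation-induced asymmetric transformation, mirror image of the known (−)-menthol case).

**Step 3**
Reactants: 4 (5S)-5-[(1S,2R,5S)-menthyloxy]furan-2(5H)-one; 5 2-methyl-1,3-dithiane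
Product: 8 (3S,4S,5S)-5-[(1S,2R,5S)-menthyloxy]-4-(2-methyl-1,3-dithian-2-yl)-3-(prop-2-en-1-yl)oxolan-2-one, via lithiated dithiane 6 (not isolated), via lithium enolate 7 (not isolated)
Conditions: 5, n-BuLi, THF, −20 °C; then 4, −78 °C; then allyl bromide, DMPU, −78 → −30 °C
Reagents that add atoms: allyl bromide, C=CCBr
Why: Tandem Michael addition–enolate alkylation: the sulfur-stabilised carbanion adds 1,4 anti to the menthyloxy group (setting the future C-3a) and the enolate is allylated anti to the new dithianyl group.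

**Step 4**
Reactants: 8 the all-trans lactone
Product: 10 (3R,4S,5S)-3-methyl-5-[(1S,2R,5S)-menthyloxy]-4-(2-methyl-1,3-dithian-2-yl)-3-(prop-2-en-1-yl)oxolan-2-one, via lithium enolate 9 (not isolated)
Conditions: LiN(i-Pr)2, THF, −78 °C; MeI, DMPU, −78 → −30 °C
Reagents that add atoms: iodomethane, CI
Why: Enolate alkylation in which MeI enters the planar lactone enolate on the face opposite the bulky dithianyl group, so methyl ends trans and allyl cis to it, fixing the quaternary centre (future C-8a).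

**Step 5**
Reactants: 10 the quaternary lactone acetal
Product: 12 (3R,4S)-3-methyl-4-(2-methyl-1,3-dithian-2-yl)-3-(prop-2-en-1-yl)oxolan-2-one, via hydroxy lactone 11 (not isolated)
Conditions: TFA–H2O (4:1), 40 °C; evaporate; NaBH4, EtOH, 0 °C → rt; then 1 M HCl
Reagents that add atoms: water, O
Why: Acylal hydrolysis releases menthol and the pseudo-acid, whose open aldehyde form is reduced by borohydride and relactonises on acidification; neither stereocentre is touched.

**Step 6**
Reactants: 12 the γ-lactone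
Product: 13 (3R,4S)-3-methyl-4-(2-methyl-1,3-dithian-2-yl)-3-(prop-2-en-1-yl)oxolan-2-ol (anomer mixture)
Conditions: i-Bu2AlH (1.1 equiv), CH2Cl2, −78 °C; aq. KNaC4H4O6
Reagents that add atoms: none
Why: Partial lactone reduction stops at the aluminium hemiacetal at low temperature (lactone-to-lactol reduction); the dithiane masks the ketone.

**Step 7**
Reactants: 13 the lactol
Product: 14 (2S,3R)-3-(1,3-dithian-2-yl)-3-methyl-2-(2-methyl-1,3-dithian-2-yl)hex-5-en-1-ol
Conditions: HS(CH2)3SH, BF3·OEt2 (cat.), CH2Cl2, −20 → 0 °C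
Reagents that add atoms: propane-1,3-dithiol, SCCCS
Why: Lewis-acid thioacetalisation opens the lactol to the open-chain dithiane, which frees the primary alcohol and so differentiates the two oxygenated carbons.

**Step 8**
Reactants: 14 the bis-dithiane alcohol
Product: 15 tert-butyldimethylsilyl ether of 14
Conditions: TBSCl, imidazole, DMF, rt
Reagents that add atoms: tert-butyldimethylsilyl chloride, CC(C)(C)[Si](C)(C)Cl
Why: Standard silylation of the primary alcohol, so that no free β-hydroxyl is present when the ketone is unmasked.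

**Step 9**
Reactants: 15 the silyl ether
Product: 16 (2R,3S)-3-({[tert-butyl(dimethyl)silyl]oxy}methyl)-2-methyl-4-oxo-2-(prop-2-en-1-yl)pentanal
Conditions: MeI, CaCO3, MeCN–H2O (4:1), 45 °C
Reagents that add atoms: water, O
Why: Alkylative hydrolysis (S-methylation, then water) removes both dithianes under near-neutral conditions, giving the 1,4-keto aldehyde without epimerising the α-CH.

**Step 10**
Reactants: 16 the keto aldehyde
Product: 18 (4S,5S)-5-({[tert-butyl(dimethyl)silyl]oxy}methyl)-4-methyl-4-(prop-2-en-1-yl)cyclopent-2-en-1-one, via aldol adduct 17 (not isolated)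
Conditions: KOH, EtOH, 0 °C → rt
Reagents that add atoms: none
Why: Intramolecular aldol condensation in which the methyl ketone enolate attacks the non-enolisable neopentyl aldehyde and E1cB dehydration gives the cyclopentenone; no stereocentre is formed or used.

**Step 11**
Reactants: 18 the cyclopentenone
Product: 19 (2S,3R)-2-({[tert-butyl(dimethyl)silyl]oxy}methyl)-3-methyl-3-(prop-2-en-1-yl)cyclopentan-1-one
Conditions: [(Ph3P)CuH]6, benzene, H2O (few equiv), rt
Reagents that add atoms: none
Why: Copper hydride conjugate reduction saturates only the enone C=C; the isolated allyl group and silyl ether are inert.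

**Step 12**
Reactants: 19 the cyclopentanone
Product: 20 (1R,2S,3R)-2-({[tert-butyl(dimethyl)silyl]oxy}methyl)-3-methyl-1-(propan-2-yl)-3-(prop-2-en-1-yl)cyclopentan-1-ol
Conditions: i-PrMgCl, CeCl3 (anhydrous), THF, −78 → 0 °C; aq. NH4Cl
Reagents that add atoms: isopropylmagnesium chloride, CC(C)[Mg]Cl
Why: Organocerium 1,2-addition suppresses enolisation and reduction, and attack anti to the adjacent CH2OTBS group places the new hydroxyl cis to it (future C-3).

**Step 13**
Reactants: 20 the tertiary alcohol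
Product: 21 (1R,2S,3R)-2-(hydroxymethyl)-3-methyl-1-(propan-2-yl)-3-(prop-2-en-1-yl)cyclopentan-1-ol
Conditions: Bu4NF, THF, rt
Reagents that add atoms: none
Why: Fluoride-mediated desilylation.

**Step 14**
Reactants: 21 the diol
Product: 22 (1R,2R,5R)-2-hydroxy-5-methyl-2-(propan-2-yl)-5-(prop-2-en-1-yl)cyclopentane-1-carbaldehyde
Conditions: Dess–Martin periodinane, CH2Cl2, 0 °C → rt; used crude
Reagents that add atoms: none
Why: Dess–Martin oxidation of the primary alcohol (the tertiary one cannot be oxidised); the α-centre is safe because the formyl group already sits trans to the isopropyl group.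

**Step 15**
Reactants: 22 the β-hydroxy aldehyde; 23 2-methylallylmagnesium chloride
Product: 26 (1R,2S,3R)-2-[(1S)-1-hydroxy-3-methylbut-3-en-1-yl]-3-methyl-1-(propan-2-yl)-3-(prop-2-en-1-yl)cyclopentan-1-ol, via methallyl diisopinocampheylborane 24 (not isolated), via borinate ester 25 (not isolated)
Conditions: 23, (−)-Ipc2BOMe, Et2O, −78 °C → rt; then 22, −78 °C; NaOH, H2O2, rt
Reagents that add atoms: none
Why: Brown asymmetric carbonyl methallylation: the (+)-α-pinene-derived allylborane adds through a closed chair transition state to the Si face of the aldehyde, giving the (S)-carbinol (future C-4) under reagent control.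

**Step 16**
Reactants: 26 the diene diol
Product: 27 (3R,3aS,4S,8aR)-6,8a-dimethyl-3-(propan-2-yl)-1,2,3,3a,4,5,8,8a-octahydroazulene-3,4-diol
Conditions: second-generation Grubbs catalyst (H2IMes)(PCy3)Cl2Ru=CHPh (5 mol %), CH2Cl2 (3 mM), 40 °C
Reagents that add atoms: none
Why: Ring-closing metathesis of the allyl and methallyl alkenes forms the trisubstituted cycloheptene, trans-fused because the two chains are trans on the cyclopentane.

**Step 17**
Reactants: 27 the diol; 28 O-acetylsalicyloyl chloride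
Product: 29 (3R,3aS,4S,8aR)-3-hydroxy-6,8a-dimethyl-3-(propan-2-yl)-1,2,3,3a,4,5,8,8a-octahydroazulen-4-yl 2-(acetyloxy)benzoate
Conditions: pyridine, DMAP (cat.), CH2Cl2, 0 °C → rt
Reagents that add atoms: none
Why: DMAP-catalysed acylation of the secondary hydroxyl; the hindered tertiary alcohol does not react.

**Step 18**
Reactants: 29 the acetylsalicylate
Product: 30 (3R,3aS,4S,8aR)-3-hydroxy-6,8a-dimethyl-3-(propan-2-yl)-1,2,3,3a,4,5,8,8a-octahydroazulen-4-yl 2-hydroxybenzoate (target)
Conditions: pyrrolidine, CH2Cl2, 0 °C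
Reagents that add atoms: none
Why: Aminolysis of the activated aryl acetate is much faster than attack on the hindered alkyl salicylate, which frees the phenol.

**Compound list**
1 | furfural (furan-2-carbaldehyde) | O=Cc1ccco1 | starting material
2 | 5-hydroxyfuran-2(5H)-one, racemic | O=C1C=CC(O)O1 | intermediate
3 | (+)-menthol, (1S,2R,5S)-5-methyl-2-(propan-2-yl)cyclohexan-1-ol | O[C@H]1C[C@@H](C)CC[C@@H]1C(C)C | starting material
4 | (5S)-5-[(1S,2R,5S)-menthyloxy]furan-2(5H)-one | O=C1C=C[C@@H](O[C@H]2C[C@@H](C)CC[C@@H]2C(C)C)O1 | intermediate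
5 | 2-methyl-1,3-dithiane | CC1SCCCS1 | starting material
6 | 2-lithio-2-methyl-1,3-dithiane (formed in the flask) | [Li]C1(C)SCCCS1 | intermediate
7 | lithium enolate of the Michael adduct, dithianyl trans to menthyloxy (formed in the flask) | [Li]OC1=C[C@H](C2(C)SCCCS2)[C@@H](O[C@H]2C[C@@H](C)CC[C@@H]2C(C)C)O1 | intermediate
8 | (3S,4S,5S)-5-[(1S,2R,5S)-menthyloxy]-4-(2-methyl-1,3-dithian-2-yl)-3-(prop-2-en-1-yl)oxolan-2-one (all-trans) | C=CC[C@@H]1C(=O)O[C@H](O[C@H]2C[C@@H](C)CC[C@@H]2C(C)C)[C@H]1C3(C)SCCCS3 | intermediate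
9 | lithium enolate of 8 (formed in the flask) | C=CCC1=C(O[Li])O[C@H](O[C@H]2C[C@@H](C)CC[C@@H]2C(C)C)[C@H]1C3(C)SCCCS3 | intermediate
10 | (3R,4S,5S)-3-methyl-5-[(1S,2R,5S)-menthyloxy]-4-(2-methyl-1,3-dithian-2-yl)-3-(prop-2-en-1-yl)oxolan-2-one (methyl trans to dithianyl) | C=CC[C@@]1(C)C(=O)O[C@H](O[C@H]2C[C@@H](C)CC[C@@H]2C(C)C)[C@H]1C3(C)SCCCS3 | intermediate
11 | (3R,4S)-5-hydroxy-3-methyl-4-(2-methyl-1,3-dithian-2-yl)-3-(prop-2-en-1-yl)oxolan-2-one, anomer mixture (formed in the flask) | C=CC[C@@]1(C)C(=O)OC(O)[C@H]1C3(C)SCCCS3 | intermediate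
12 | (3R,4S)-3-methyl-4-(2-methyl-1,3-dithian-2-yl)-3-(prop-2-en-1-yl)oxolan-2-one | C=CC[C@@]1(C)C(=O)OC[C@H]1C3(C)SCCCS3 | intermediate
13 | (3R,4S)-3-methyl-4-(2-methyl-1,3-dithian-2-yl)-3-(prop-2-en-1-yl)oxolan-2-ol, anomer mixture | C=CC[C@@]1(C)C(O)OC[C@H]1C3(C)SCCCS3 | intermediate
14 | (2S,3R)-3-(1,3-dithian-2-yl)-3-methyl-2-(2-methyl-1,3-dithian-2-yl)hex-5-en-1-ol | C=CC[C@@](C)(C1SCCCS1)[C@@H](CO)C2(C)SCCCS2 | intermediate
15 | tert-butyldimethylsilyl ether of 14 | C=CC[C@@](C)(C1SCCCS1)[C@@H](CO[Si](C)(C)C(C)(C)C)C2(C)SCCCS2 | intermediate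
16 | (2R,3S)-3-({[tert-butyl(dimethyl)silyl]oxy}methyl)-2-methyl-4-oxo-2-(prop-2-en-1-yl)pentanal | C=CC[C@@](C)(C=O)[C@@H](CO[Si](C)(C)C(C)(C)C)C(C)=O | intermediate
17 | (2S,3R)-2-({[tert-butyl(dimethyl)silyl]oxy}methyl)-4-hydroxy-3-methyl-3-(prop-2-en-1-yl)cyclopentan-1-one, carbinol epimers (formed in the flask) | C=CC[C@@]1(C)C(O)CC(=O)[C@@H]1CO[Si](C)(C)C(C)(C)C | intermediate
18 | (4S,5S)-5-({[tert-butyl(dimethyl)silyl]oxy}methyl)-4-methyl-4-(prop-2-en-1-yl)cyclopent-2-en-1-one | C=CC[C@@]1(C)C=CC(=O)[C@@H]1CO[Si](C)(C)C(C)(C)C | intermediate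
19 | (2S,3R)-2-({[tert-butyl(dimethyl)silyl]oxy}methyl)-3-methyl-3-(prop-2-en-1-yl)cyclopentan-1-one | C=CC[C@@]1(C)CCC(=O)[C@@H]1CO[Si](C)(C)C(C)(C)C | intermediate
20 | (1R,2S,3R)-2-({[tert-butyl(dimethyl)silyl]oxy}methyl)-3-methyl-1-(propan-2-yl)-3-(prop-2-en-1-yl)cyclopentan-1-ol | C=CC[C@@]1(C)CC[C@@](O)(C(C)C)[C@@H]1CO[Si](C)(C)C(C)(C)C | intermediate
21 | (1R,2S,3R)-2-(hydroxymethyl)-3-methyl-1-(propan-2-yl)-3-(prop-2-en-1-yl)cyclopentan-1-ol | C=CC[C@@]1(C)CC[C@@](O)(C(C)C)[C@@H]1CO | intermediate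
22 | (1R,2R,5R)-2-hydroxy-5-methyl-2-(propan-2-yl)-5-(prop-2-en-1-yl)cyclopentane-1-carbaldehyde | C=CC[C@@]1(C)CC[C@@](O)(C(C)C)[C@@H]1C=O | intermediate
23 | 2-methylallylmagnesium chloride, CH2=C(CH3)CH2MgCl | C=C(C)C[Mg]Cl | starting material
24 | (−)-B-(2-methylallyl)diisopinocampheylborane, isopinocampheyl groups from (+)-α-pinene (formed in the flask) | C=C(C)CB([C@@H]1C[C@@H]2C[C@H]([C@H]1C)C2(C)C)[C@@H]1C[C@@H]2C[C@H]([C@H]1C)C2(C)C | intermediate
25 | diisopinocampheylborinate of 26 at the new secondary oxygen (formed in the flask) | C=CC[C@@]1(C)CC[C@@](O)(C(C)C)[C@@H]1[C@@H](OB([C@@H]2C[C@@H]3C[C@H]([C@H]2C)C3(C)C)[C@@H]2C[C@@H]3C[C@H]([C@H]2C)C3(C)C)CC(C)=C | intermediate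
26 | (1R,2S,3R)-2-[(1S)-1-hydroxy-3-methylbut-3-en-1-yl]-3-methyl-1-(propan-2-yl)-3-(prop-2-en-1-yl)cyclopentan-1-ol | C=CC[C@@]1(C)CC[C@@](O)(C(C)C)[C@@H]1[C@@H](O)CC(C)=C | intermediate
27 | (3R,3aS,4S,8aR)-6,8a-dimethyl-3-(propan-2-yl)-1,2,3,3a,4,5,8,8a-octahydroazulene-3,4-diol | CC1=CC[C@@]2(C)CC[C@@](O)(C(C)C)[C@@H]2[C@@H](O)C1 | intermediate
28 | O-acetylsalicyloyl chloride (2-acetoxybenzoyl chloride) | CC(=O)Oc1ccccc1C(Cl)=O | starting material
29 | (3R,3aS,4S,8aR)-3-hydroxy-6,8a-dimethyl-3-(propan-2-yl)-1,2,3,3a,4,5,8,8a-octahydroazulen-4-yl 2-(acetyloxy)benzoate | CC1=CC[C@@]2(C)CC[C@@](O)(C(C)C)[C@@H]2[C@@H](OC(=O)c2ccccc2OC(C)=O)C1 | intermediate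
30 | (3R,3aS,4S,8aR)-3-hydroxy-6,8a-dimethyl-3-(propan-2-yl)-1,2,3,3a,4,5,8,8a-octahydroazulen-4-yl 2-hydroxybenzoate | CC1=CC[C@@]2(C)CC[C@@](O)(C(C)C)[C@@H]2[C@@H](OC(=O)c2ccccc2O)C1 | target

**Totals and risks**
Total step count: 18. Longest linear sequence: 18 steps (1 → 30).

The three steps most likely to fail:

Step 10 (base-mediated aldol condensation). Hydroxide could epimerise the ketone α-CH or eliminate the β-silyloxy group. The fallback sets out from 16: soft enolisation (TMSOTf, Et3N, CH2Cl2, −20 °C) gives the terminal trimethylsilyl enol ether F1. BF3·OEt2 at −78 °C then closes the ring by an intramolecular Mukaiyama aldol addition, and aldol 17 is isolated. Mesylation (MsCl, Et3N) gives mesylate F2, and DBU elimination returns to the route at 18, with no hydroxide or alkoxide ever present.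

Step 12 (isopropyl addition to the hindered ketone). The secondary Grignard reagent may reduce or enolise 19 instead of adding. The fallback sets out from 19: the non-reducing sp2 nucleophile CH2=C(CH3)MgBr with CeCl3 (THF, −78 °C) adds with the same facial preference to give isopropenyl carbinol F3. Hydrogen-atom-transfer hydrogenation (Mn(dpm)3 cat., PhSiH3, t-BuOOH, i-PrOH, rt) then reduces the 1,1-disubstituted alkene, which gives a tertiary radical, in preference to the monosubstituted allyl group, and the route is rejoined at 20.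

Step 15 (reagent-controlled methallylation of a congested α-branched aldehyde). The substrate bias is unknown and could oppose the reagent. The fallback sets out from 22: Grignard reagent 23 is added directly (THF, −78 °C) to give the carbinol epimer mixture F4. Ring-closing metathesis as in step 16 gives the bicyclic diol epimer mixture F5. Dess–Martin oxidation of the secondary alcohol gives β-hydroxy ketone F6. Hydroxyl-directed reduction with Me4NBH(OAc)3 in MeCN–AcOH (Evans–Saksena) delivers hydride from boron bound to the tertiary hydroxyl to the same face of the ketone, giving the 4-hydroxyl trans to it, and the route is rejoined at 27.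

**Further compounds**
F1 | step 10 | (2R,3S)-3-({[tert-butyl(dimethyl)silyl]oxy}methyl)-2-methyl-2-(prop-2-en-1-yl)-4-[(trimethylsilyl)oxy]pent-4-enal | C=CC[C@@](C)(C=O)[C@@H](CO[Si](C)(C)C(C)(C)C)C(=C)O[Si](C)(C)C
F2 | step 10 | methanesulfonate of aldol 17 | C=CC[C@@]1(C)C(OS(C)(=O)=O)CC(=O)[C@@H]1CO[Si](C)(C)C(C)(C)C
F3 | step 12 | analogue of 20 carrying prop-1-en-2-yl in place of propan-2-yl, same spatial arrangement | C=CC[C@@]1(C)CC[C@@](O)(C(C)=C)[C@@H]1CO[Si](C)(C)C(C)(C)C
F4 | step 15 | 26 as a mixture of epimers at the new secondary carbinol | C=CC[C@@]1(C)CC[C@@](O)(C(C)C)[C@@H]1C(O)CC(C)=C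
F5 | step 15 | 27 as a mixture of epimers at C-4 | CC1=CC[C@@]2(C)CC[C@@](O)(C(C)C)[C@@H]2C(O)C1
F6 | step 15 | (3R,3aR,8aR)-3-hydroxy-6,8a-dimethyl-3-(propan-2-yl)-2,3,3a,5,8,8a-hexahydroazulen-4(1H)-one | CC1=CC[C@@]2(C)CC[C@@](O)(C(C)C)[C@@H]2C(=O)C1
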